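**Retrosynthetic overview**
1. Target 19 comes from diene lactone 18 by peracid epoxidation of C4=C5 (the only electron-rich alkene); 18 comes from alcohol 17 by O8 methacrylation.
2. 17 comes from acyclic aldehyde 15 in one flask: ring-closing metathesis makes the lactone ring as a 3-(bromomethyl)butenolide, then CrCl2 joins C7 to C8 and closes the ten-membered ring (sets C7 and C8).
3. 15 comes from enal 11 by catalyst-controlled vinyl addition (C6), acrylate ester formation and cleavage of a dioxolane to aldehyde C8.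
4. 11 comes from (Z)-2-iodoenoate 7 and (S)-glyceraldehyde acetonide 8 by Ni/Cr coupling (C9–C10 bond, C9 centre); 7 comes from geranyl acetate 1 (C1–C6, C15) and ylide 4 (C10, C14).
5. Ring order: lactone and carbocycle together in step 10, oxirane last in step 12.

Assumption: compounds 4, 8 and 13 are bought; ring positions are quoted in germacrane numbering (C1–C15, lactone oxygen on C6).

Step 1
Reactants: 1 geranyl acetate
Product: 3 (2E)-3-methyl-6-oxohex-2-en-1-yl acetate, via 6,7-epoxygeranyl acetate 2 (not isolated)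
Conditions: mCPBA (1.05 equiv), CH2Cl2, 0 °C; then H5IO6 (1.2 equiv), THF/H2O, 0 °C to rt
Reagents that add atoms: mCPBA, OOC(=O)c1cccc(Cl)c1
Why: The distal 6,7-alkene is the more electron-rich one (the 2,3-alkene is deactivated by the allylic acetate) and is epoxidised selectively (Prilezhaev reaction), after which periodic acid opens the oxirane and cleaves the glycol (Malaprade cleavage) to leave aldehyde C1 with the (E)-C4=C5 alkene of geraniol intact, no stereocentre being carried on.

Step 2
Reactants: 3 (2E)-3-methyl-6-oxohex-2-en-1-yl acetate; 4 methyl (triphenylphosphoranylidene)acetate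
Product: 6 methyl (2Z,6E)-8-(acetyloxy)-2-iodo-6-methylocta-2,6-dienoate, via methyl iodo(triphenylphosphoranylidene)acetate 5 (not isolated)
Conditions: N-iodosuccinimide (1.05 equiv), MeCN, −20 °C, 20 min; then 3, −20 °C to rt
Reagents that add atoms: N-iodosuccinimide, O=C1CCC(=O)N1I
Why: The stabilised ylide is iodinated in the flask and the iodo ylide then undergoes Wittig olefination with 3, which favours the (Z)-2-iodoenoate (iodine cis to the chain), the geometry that later places C2 cis to C9 at the C1=C10 alkene.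

Step 3
Reactants: 6 methyl (2Z,6E)-8-(acetyloxy)-2-iodo-6-methylocta-2,6-dienoate
Product: 7 methyl (2Z,6E)-8-hydroxy-2-iodo-6-methylocta-2,6-dienoate
Conditions: K2CO3 (0.1 equiv), MeOH, 0 °C
Reagents that add atoms: none
Why: Catalytic transesterification with methanol removes the primary allylic acetate so that no allylic ester meets low-valent nickel in the next step, and no stereo element is touched.

Step 4
Reactants: 7 methyl (2Z,6E)-8-hydroxy-2-iodo-6-methylocta-2,6-dienoate; 8 (4S)-2,2-dimethyl-1,3-dioxolane-4-carbaldehyde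
Product: 9 methyl (2E,6E)-2-[(R)-[(4S)-2,2-dimethyl-1,3-dioxolan-4-yl](hydroxy)methyl]-8-hydroxy-6-methylocta-2,6-dienoate
Conditions: CrCl2 (4 equiv), NiCl2 (2 mol %), DMSO, 25 °C
Reagents that add atoms: none
Why: Nozaki–Hiyama–Kishi coupling in which zerovalent nickel inserts into the C–I bond, the alkenyl group passes to chromium with retention of alkene geometry and adds to aldehyde 8 in the Felkin–Anh (anti) sense, so the (S)-dioxolane centre fixes the new carbinol C9 as (R), the free primary alcohol being tolerated.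

Step 5
Reactants: 9 methyl (2E,6E)-2-[(R)-[(4S)-2,2-dimethyl-1,3-dioxolan-4-yl](hydroxy)methyl]-8-hydroxy-6-methylocta-2,6-dienoate
Product: 10 methyl (2E,6E)-2-[(R)-[(4S)-2,2-dimethyl-1,3-dioxolan-4-yl](hydroxy)methyl]-6-methyl-8-oxoocta-2,6-dienoate
Conditions: TEMPO (10 mol %), PhI(OAc)2 (1.1 equiv), CH2Cl2, 25 °C
Reagents that add atoms: none
Why: The TEMPO oxoammonium oxidation with PhI(OAc)2 as terminal oxidant converts the primary allylic alcohol much faster than the hindered secondary one and stops at the (E)-enal, leaving C9 untouched.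

Step 6
Reactants: 10 methyl (2E,6E)-2-[(R)-[(4S)-2,2-dimethyl-1,3-dioxolan-4-yl](hydroxy)methyl]-6-methyl-8-oxoocta-2,6-dienoate
Product: 11 methyl (2E,6E)-2-[(R)-(acetyloxy)[(4S)-2,2-dimethyl-1,3-dioxolan-4-yl]methyl]-6-methyl-8-oxoocta-2,6-dienoate
Conditions: Ac2O (1.5 equiv), pyridine, DMAP (5 mol %), CH2Cl2, 0 °C
Reagents that add atoms: acetic anhydride, CC(=O)OC(C)=O
Why: DMAP-catalysed acylation (esterification) puts the acetate of the target on O9 with retention at C9.

Step 7
Reactants: 11 methyl (2E,6E)-2-[(R)-(acetyloxy)[(4S)-2,2-dimethyl-1,3-dioxolan-4-yl]methyl]-6-methyl-8-oxoocta-2,6-dienoate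
Product: 12 methyl (2E,6E,8S)-2-[(R)-(acetyloxy)[(4S)-2,2-dimethyl-1,3-dioxolan-4-yl]methyl]-8-hydroxy-6-methyldeca-2,6,9-trienoate
Conditions: Zn(CH=CH2)2 (2.0 equiv), (−)-DAIB (10 mol %), toluene/Et2O, −20 °C; aq NH4Cl
Reagents that add atoms: divinylzinc, C=C[Zn]C=C
Why: Amino-alcohol-catalysed 1,2-addition of an alkenylzinc to an aldehyde in which the (−)-DAIB zinc chelate delivers vinyl to the enal face that gives the (S)-carbinol (the sense known for dialkylzinc additions to (E)-enals), setting C6 under catalyst control while esters, acetate and acetonide are inert to the organozinc.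

Step 8
Reactants: 12 methyl (2E,6E,8S)-2-[(R)-(acetyloxy)[(4S)-2,2-dimethyl-1,3-dioxolan-4-yl]methyl]-8-hydroxy-6-methyldeca-2,6,9-trienoate; 13 2-(bromomethyl)prop-2-enoic acid
Product: 14 methyl (2E,6E,8S)-2-[(R)-(acetyloxy)[(4S)-2,2-dimethyl-1,3-dioxolan-4-yl]methyl]-8-{[2-(bromomethyl)prop-2-enoyl]oxy}-6-methyldeca-2,6,9-trienoate
Conditions: DCC (1.2 equiv), DMAP (5 mol %), CH2Cl2, −10 °C
Reagents that add atoms: none
Why: Steglich esterification acylates the bis-allylic alcohol without breaking its C–O bond, so C6 is retained and the vinyl and acrylate alkenes are placed in reach of each other for metathesis.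

Step 9
Reactants: 14 methyl (2E,6E,8S)-2-[(R)-(acetyloxy)[(4S)-2,2-dimethyl-1,3-dioxolan-4-yl]methyl]-8-{[2-(bromomethyl)prop-2-enoyl]oxy}-6-methyldeca-2,6,9-trienoate
Product: 15 methyl (2E,6E,8S)-2-[(1R)-1-(acetyloxy)-2-oxoethyl]-8-{[2-(bromomethyl)prop-2-enoyl]oxy}-6-methyldeca-2,6,9-trienoate
Conditions: H5IO6 (1.5 equiv), EtOAc, 25 °C; crude aldehyde used at once
Reagents that add atoms: none
Why: Periodic acid hydrolyses the terminal acetonide and cleaves the freed 1,2-diol in the same flask (Malaprade cleavage), which excises the auxiliary dioxolane stereocentre and unmasks aldehyde C8 next to the intact (R)-C9 acetate.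

Step 10
Reactants: 15 methyl (2E,6E,8S)-2-[(1R)-1-(acetyloxy)-2-oxoethyl]-8-{[2-(bromomethyl)prop-2-enoyl]oxy}-6-methyldeca-2,6,9-trienoate
Product: 17 methyl (3aR,4R,5R,6E,10E,11aR)-5-(acetyloxy)-4-hydroxy-10-methyl-3-methylidene-2-oxo-2,3,3a,4,5,8,9,11a-octahydrocyclodeca[b]furan-6-carboxylate, via bromomethyl butenolide aldehyde 16 (not isolated)
Conditions: second-generation Grubbs catalyst (10 mol %), toluene, 70 °C; then the cooled solution is added over 8 h to CrCl2 (8 equiv), DMF/THF, 25 °C, final 1 mM; pH 7 buffer quench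
Reagents that add atoms: none
Why: Proposed new method: ring-closing metathesis of the vinyl group onto the 2-(bromomethyl)acrylate first closes the lactone ring as a 3-(bromomethyl)butenolide, whose allylic bromide is then reduced by CrCl2 to a 2-(alkoxycarbonyl)allylchromium that attacks aldehyde C8 through its γ-carbon C7 in a chair Zimmerman–Traxler transition state and so closes the ten-membered ring, attack anti to the C5 side chain on C6 giving the trans lactone (C7) and the ring-locked (E)-type allyl geometry with C9 pseudo-equatorial giving the anti C7/C8 relationship (C8), the closest known reactions being intermolecular chromium or zinc allylations of aldehydes with 3-(bromomethyl)furan-2(5H)-ones and chromium-mediated Barbier macrocyclisations to ten-membered germacranolide rings.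

Step 11
Reactants: 17 methyl (3aR,4R,5R,6E,10E,11aR)-5-(acetyloxy)-4-hydroxy-10-methyl-3-methylidene-2-oxo-2,3,3a,4,5,8,9,11a-octahydrocyclodeca[b]furan-6-carboxylate
Product: 18 methyl (3aS,4R,5R,6E,10E,11aR)-5-(acetyloxy)-10-methyl-3-methylidene-4-[(2-methylprop-2-enoyl)oxy]-2-oxo-2,3,3a,4,5,8,9,11a-octahydrocyclodeca[b]furan-6-carboxylate
Conditions: methacrylic anhydride (3 equiv), Et3N, DMAP (0.2 equiv), CH2Cl2, 0 °C
Reagents that add atoms: methacrylic anhydride, C=C(C)C(=O)OC(=O)C(C)=C
Why: DMAP-catalysed esterification of the secondary C8 alcohol with the anhydride proceeds with retention (the 3a descriptor changes only through ligand priority) and removes the free hydroxyl that could otherwise attack the lactone or the neighbouring acetate.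

Step 12
Reactants: 18 methyl (3aS,4R,5R,6E,10E,11aR)-5-(acetyloxy)-10-methyl-3-methylidene-4-[(2-methylprop-2-enoyl)oxy]-2-oxo-2,3,3a,4,5,8,9,11a-octahydrocyclodeca[b]furan-6-carboxylate
Product: 19 methyl (1S,2R,4R,7E,9R,10R,11R)-9-(acetyloxy)-4-methyl-12-methylidene-10-[(2-methylprop-2-enoyl)oxy]-13-oxo-3,14-dioxatricyclo[9.3.0.0^2,4]tetradec-7-ene-8-carboxylate
Conditions: mCPBA (1.1 equiv), CH2Cl2, 0 °C
Reagents that add atoms: mCPBA, OOC(=O)c1cccc(Cl)c1
Why: Prilezhaev epoxidation in which the peracid reacts only with the C4=C5 alkene (the other three alkenes are conjugated to carbonyl groups) and approaches its outer face in the folded cyclodecadiene (ring-cis C1=C10, ring-trans C4=C5), the trans-fused lactone blocking the inner face, which gives the trans (4R,5R)-oxirane as in peracid epoxidations of 4,5-unsaturated germacranolides to parthenolide-type epoxides.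

**Compound list**
1 | geranyl acetate, (2E)-3,7-dimethylocta-2,6-dien-1-yl acetate | CC(C)=CCC/C(C)=C/COC(C)=O | starting material
2 | (2E)-5-(3,3-dimethyloxiran-2-yl)-3-methylpent-2-en-1-yl acetate (6,7-epoxygeranyl acetate, racemic at the oxirane) | CC1(C)OC1CC/C(C)=C/COC(C)=O | intermediate
3 | (2E)-3-methyl-6-oxohex-2-en-1-yl acetate | O=CCC/C(C)=C/COC(C)=O | intermediate
4 | methyl (triphenylphosphoranylidene)acetate | COC(=O)C=P(c1ccccc1)(c1ccccc1)c1ccccc1 | starting material
5 | methyl iodo(triphenylphosphoranylidene)acetate | COC(=O)C(I)=P(c1ccccc1)(c1ccccc1)c1ccccc1 | intermediate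
6 | methyl (2Z,6E)-8-(acetyloxy)-2-iodo-6-methylocta-2,6-dienoate | COC(=O)/C(I)=C/CC/C(C)=C/COC(C)=O | intermediate
7 | methyl (2Z,6E)-8-hydroxy-2-iodo-6-methylocta-2,6-dienoate | COC(=O)/C(I)=C/CC/C(C)=C/CO | intermediate
8 | (4S)-2,2-dimethyl-1,3-dioxolane-4-carbaldehyde | O=C[C@@H]1COC(C)(C)O1 | starting material
9 | methyl (2E,6E)-2-[(R)-[(4S)-2,2-dimethyl-1,3-dioxolan-4-yl](hydroxy)methyl]-8-hydroxy-6-methylocta-2,6-dienoate | COC(=O)/C(=C/CC/C(C)=C/CO)[C@@H](O)[C@@H]1COC(C)(C)O1 | intermediate
10 | methyl (2E,6E)-2-[(R)-[(4S)-2,2-dimethyl-1,3-dioxolan-4-yl](hydroxy)methyl]-6-methyl-8-oxoocta-2,6-dienoate | COC(=O)/C(=C/CC/C(C)=C/C=O)[C@@H](O)[C@@H]1COC(C)(C)O1 | intermediate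
11 | methyl (2E,6E)-2-[(R)-(acetyloxy)[(4S)-2,2-dimethyl-1,3-dioxolan-4-yl]methyl]-6-methyl-8-oxoocta-2,6-dienoate | COC(=O)/C(=C/CC/C(C)=C/C=O)[C@@H](OC(C)=O)[C@@H]1COC(C)(C)O1 | intermediate
12 | methyl (2E,6E,8S)-2-[(R)-(acetyloxy)[(4S)-2,2-dimethyl-1,3-dioxolan-4-yl]methyl]-8-hydroxy-6-methyldeca-2,6,9-trienoate | COC(=O)/C(=C/CC/C(C)=C/[C@H](C=C)O)[C@@H](OC(C)=O)[C@@H]1COC(C)(C)O1 | intermediate
13 | 2-(bromomethyl)prop-2-enoic acid | C=C(CBr)C(=O)O | starting material
14 | methyl (2E,6E,8S)-2-[(R)-(acetyloxy)[(4S)-2,2-dimethyl-1,3-dioxolan-4-yl]methyl]-8-{[2-(bromomethyl)prop-2-enoyl]oxy}-6-methyldeca-2,6,9-trienoate | COC(=O)/C(=C/CC/C(C)=C/[C@H](C=C)OC(=O)C(=C)CBr)[C@@H](OC(C)=O)[C@@H]1COC(C)(C)O1 | intermediate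
15 | methyl (2E,6E,8S)-2-[(1R)-1-(acetyloxy)-2-oxoethyl]-8-{[2-(bromomethyl)prop-2-enoyl]oxy}-6-methyldeca-2,6,9-trienoate | COC(=O)/C(=C/CC/C(C)=C/[C@H](C=C)OC(=O)C(=C)CBr)[C@@H](OC(C)=O)C=O | intermediate
16 | methyl (2E,6E)-2-[(1R)-1-(acetyloxy)-2-oxoethyl]-7-[(2R)-4-(bromomethyl)-5-oxo-2,5-dihydrofuran-2-yl]-6-methylhepta-2,6-dienoate | COC(=O)/C(=C/CC/C(C)=C/[C@H]1OC(=O)C(CBr)=C1)[C@@H](OC(C)=O)C=O | intermediate
17 | methyl (3aR,4R,5R,6E,10E,11aR)-5-(acetyloxy)-4-hydroxy-10-methyl-3-methylidene-2-oxo-2,3,3a,4,5,8,9,11a-octahydrocyclodeca[b]furan-6-carboxylate | O[C@@H]1[C@H]2C(=C)C(=O)O[C@@H]2/C=C(C)/CC/C=C(/C(=O)OC)[C@H]1OC(C)=O | intermediate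
18 | methyl (3aS,4R,5R,6E,10E,11aR)-5-(acetyloxy)-10-methyl-3-methylidene-4-[(2-methylprop-2-enoyl)oxy]-2-oxo-2,3,3a,4,5,8,9,11a-octahydrocyclodeca[b]furan-6-carboxylate | C=C(C)C(=O)O[C@@H]1[C@H]2C(=C)C(=O)O[C@@H]2/C=C(C)/CC/C=C(/C(=O)OC)[C@H]1OC(C)=O | intermediate
19 | methyl (1S,2R,4R,7E,9R,10R,11R)-9-(acetyloxy)-4-methyl-12-methylidene-10-[(2-methylprop-2-enoyl)oxy]-13-oxo-3,14-dioxatricyclo[9.3.0.0^2,4]tetradec-7-ene-8-carboxylate (CNP0153978.7) | C=C(C)C(=O)O[C@@H]1[C@H]2C(=C)C(=O)O[C@@H]2[C@H]2O[C@]2(C)CC/C=C(/C(=O)OC)[C@H]1OC(C)=O | target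

**Step count and risks**
Total step count: 12. Longest linear sequence: 12 (from geranyl acetate 1; 4, 8 and 13 are bought).

Steps most likely to fail: 10, 12 and 7.

Step 10 carries the most risk. The metathesis runs next to a free, epimerisable α-acetoxy aldehyde. The ten-membered closure must override the Felkin–Anh preference of that aldehyde, which favours the C8 epimer. The trivalent chromium alkoxide at O8 could also shift the lactone from O6 to O8. The fallback sets out from 15 and comes back at 17; it gives up the single-flask double closure and moves the ring closure from a reductive chromium Barbier reaction to a redox-neutral allylboration. The metathesis is run alone and 16 is isolated. Bromide is exchanged for boron (B2pin2, Pd2(dba)3 2.5 mol %, KOAc, toluene, 50 °C) to give pinacol allylboronate F1. The ring is then closed by Sc(OTf)3-catalysed intramolecular allylboration at high dilution through a closed six-membered transition state, with no low-valent metal and no metal alkoxide, and aqueous work-up gives 17.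

Step 12 depends on the ring conformation for face selectivity. The fallback sets out from 18 and comes back at 19; it applies if the peracid delivers oxygen to the wrong face, and it inverts the facial outcome through a halohydrin. NBS in THF/H2O at 0 °C puts the bromonium ion on the face the peracid uses, and water opens it at tertiary C4 from the other face to give bromohydrin F2. K2CO3 in acetone then closes the oxirane with inversion at C5 to give 19.

Step 7 is a catalyst-controlled vinyl transfer to a polyfunctional enal, and any loss of selectivity appears as the C6 epimer. The fallback sets out from 11 and comes back at 12; it replaces catalytic asymmetric addition by unselective addition followed by reagent-controlled reduction. Vinylmagnesium bromide (THF, −78 °C) gives 12 mixed with the (8R) epimer F3. The mixture is oxidised (MnO2, CH2Cl2) to dienone F4, which is reduced with (R)-Me-CBS oxazaborolidine (20 mol %) and catecholborane in toluene at −78 °C to 12.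

Further compounds
F1 | step 10 | methyl (2E,6E)-2-[(1R)-1-(acetyloxy)-2-oxoethyl]-6-methyl-7-[(2R)-5-oxo-4-[(4,4,5,5-tetramethyl-1,3,2-dioxaborolan-2-yl)methyl]-2,5-dihydrofuran-2-yl]hepta-2,6-dienoate | COC(=O)/C(=C/CC/C(C)=C/[C@H]1OC(=O)C(CB2OC(C)(C)C(C)(C)O2)=C1)[C@@H](OC(C)=O)C=O
F2 | step 12 | methyl (3aR,4R,5R,6E,10R,11S,11aS)-5-(acetyloxy)-11-bromo-10-hydroxy-10-methyl-3-methylidene-4-[(2-methylprop-2-enoyl)oxy]-2-oxo-2,3,3a,4,5,8,9,10,11,11a-decahydrocyclodeca[b]furan-6-carboxylate | C=C(C)C(=O)O[C@@H]1[C@H]2C(=C)C(=O)O[C@@H]2[C@H](Br)[C@@](O)(C)CC/C=C(/C(=O)OC)[C@H]1OC(C)=O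
F3 | step 7 | methyl (2E,6E,8R)-2-[(R)-(acetyloxy)[(4S)-2,2-dimethyl-1,3-dioxolan-4-yl]methyl]-8-hydroxy-6-methyldeca-2,6,9-trienoate | COC(=O)/C(=C/CC/C(C)=C/[C@@H](C=C)O)[C@@H](OC(C)=O)[C@@H]1COC(C)(C)O1
F4 | step 7 | methyl (2E,6E)-2-[(R)-(acetyloxy)[(4S)-2,2-dimethyl-1,3-dioxolan-4-yl]methyl]-6-methyl-8-oxodeca-2,6,9-trienoate | COC(=O)/C(=C/CC/C(C)=C/C(=O)C=C)[C@@H](OC(C)=O)[C@@H]1COC(C)(C)O1
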